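**Plan**

1. Numbering: na­phtho­quinone C1–C8a, side chain C1'–C5' on C2. The retrosynthesis masks the C5/C8 hydroxyls as methyl ethers, cuts the quinone ring at C1–C8a and C4–C4a (aryne + furan), cuts C2–C1' (3-furyllithium + Weinreb amide), and cuts the butanoate C–O bond.
2. Enabling feature: C1–C4 (C2 substituted) is a four-carbon unit fused through C4a/C8a to a benzo ring with identical oxygens at C5 and C8. A 3-substituted furan (its C2–C5 become C1–C4, its oxygen one quinone oxygen) and mirror-symmetric 3,6-dimethoxybenzyne can therefore combine in only one constitution.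
3. Forward order: the chain is joined to the furan first (ketone, then (R)-alcohol, then butanoate), and the silylaryl triflate is made from 2,5-dimethoxyphenol. The aryne cycloaddition then closes the future quinone ring onto the benzo ring; bridge opening/oxidation and oxidative demethylation finish the synthesis.
4. Stereochemistry: the only stereocentre, C1' (R), comes from CBS reduction of the furyl ketone with the (S)-catalyst and is acylated with retention. The bridgehead centres made in the key step are transient.

Key step: step 8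

Remark: "butylshikonin" is read as the butanoate ester shown by the SMILES; naphthazarins are tautomeric, so the 2-substituted 5,8-dihydroxy-1,4-dione drawn and its 6-substituted tautomer are one compound.

**Step 1**
Reactants: 1 2,5-dimethoxyphenol
Product: 2 2,5-dimethoxyphenyl N-isopropylcarbamate
Conditions: i-PrNCO, Et3N (cat.), CH2Cl2, rt
Reagents that add atoms: isopropyl isocyanate, CC(C)N=C=O
Why: Triethylamine-catalysed addition of the phenol to the isocyanate (carbamoylation) should be clean and installs an N–H carbamate that is a strong ortho-director after N-silylation yet can later be removed under mild base.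

**Step 2**
Reactants: 2 2,5-dimethoxyphenyl N-isopropylcarbamate
Product: 6 3,6-dimethoxy-2-(trimethylsilyl)phenyl N-isopropylcarbamate, via N-silyl carbamate 3 (not isolated), via ortho-lithiated N-silyl carbamate 4 (not isolated), via C,N-bis(silyl) carbamate 5 (not isolated)
Conditions: TMSOTf, TMEDA, Et2O, 0 °C→rt; n-BuLi (2 equiv), TMEDA, −78 °C; TMSCl, −78 °C→rt; aq. NaHSO4
Reagents that add atoms: chlorotrimethylsilane, C[Si](C)(C)Cl
Why: Directed ortho-metalation of the in situ N-silylated carbamate (Snieckus–Hoppe type) should occur only at C6, the one free position ortho to the carbamate and also ortho to a methoxy group, and at −78 °C silylation by TMSCl outruns anionic Fries rearrangement, the labile N–Si bond being hydrolysed on acidic work-up.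

**Step 3**
Reactants: 6 3,6-dimethoxy-2-(trimethylsilyl)phenyl N-isopropylcarbamate
Product: 8 3,6-dimethoxy-2-(trimethylsilyl)phenyl trifluoromethanesulfonate, via silylphenol 7 (not isolated)
Conditions: DBU, Et2NH, MeCN, 40 °C; then PhNTf2, rt
Reagents that add atoms: N-phenylbis(trifluoromethanesulfonimide), O=S(=O)(N(c1ccccc1)S(=O)(=O)C(F)(F)F)C(F)(F)F
Why: DBU induces E1cB loss of isopropyl isocyanate from the N–H carbamate (trapped by diethylamine as the urea), and the hindered silylphenoxide so released is triflated in the same pot by PhNTf2, the established carbamate-to-silyl-triflate sequence for Kobayashi aryne precursors.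

**Step 4**
Reactants: 9 4-methylpent-3-enoic acid
Product: 11 N-methoxy-N,4-dimethylpent-3-enamide, via acyl imidazolide 10 (not isolated)
Conditions: CDI, CH2Cl2, 0 °C→rt; then MeNHOMe·HCl, rt
Reagents that add atoms: N,O-dimethylhydroxylamine hydrochloride, CNOC.Cl
Why: Activation as the acyl imidazolide and aminolysis by N,O-dimethylhydroxylamine (Weinreb amide formation) run under nearly neutral conditions, which should keep the β,γ-alkene from moving into conjugation.

**Step 5**
Reactants: 12 3-bromofuran; 11 N-methoxy-N,4-dimethylpent-3-enamide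
Product: 15 1-(furan-3-yl)-4-methylpent-3-en-1-one, via furan-3-yllithium 13 (not isolated), via lithium hemiaminal alkoxide 14 (not isolated)
Conditions: n-BuLi, THF, −78 °C; then 11, −78 °C; AcOH/THF quench at −78 °C
Reagents that add atoms: none
Why: Bromine–lithium exchange at −78 °C gives 3-furyllithium without isomerisation to the 2-lithio isomer, its addition to the Weinreb amide stops at the chelated tetrahedral adduct (Weinreb ketone synthesis), and a cold acetic acid quench should release the β,γ-unsaturated ketone without over-addition or alkene migration.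

**Step 6**
Reactants: 15 1-(furan-3-yl)-4-methylpent-3-en-1-one
Product: 17 (R)-1-(furan-3-yl)-4-methylpent-3-en-1-ol, via catechol borate ester 16 (not isolated)
Conditions: (S)-Me-CBS (20 mol %), catecholborane, toluene, −78→−40 °C; MeOH, then aq. NaOH wash
Reagents that add atoms: none
Why: Corey–Bakshi–Shibata reduction: the ketone binds the catalyst boron with the flat 3-furyl group as the large substituent, so the N-bound catecholborane delivers hydride to the Si face and sets C1' as R (the same sense as acetophenone to (R)-1-phenylethanol with the (S)-catalyst), while catecholborane at low temperature does not hydroborate the trisubstituted alkene.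

**Step 7**
Reactants: 17 (R)-1-(furan-3-yl)-4-methylpent-3-en-1-ol; 18 butanoic anhydride
Product: 19 (R)-1-(furan-3-yl)-4-methylpent-3-en-1-yl butanoate
Conditions: Et3N, DMAP (cat.), CH2Cl2, 0 °C→rt
Reagents that add atoms: none
Why: DMAP-catalysed acyl transfer from the anhydride (Steglich-type acylation) esterifies the secondary alcohol at oxygen, so the C1'–O bond is untouched and the R configuration is retained.

**Step 8**
Reactants: 8 3,6-dimethoxy-2-(trimethylsilyl)phenyl trifluoromethanesulfonate; 19 (R)-1-(furan-3-yl)-4-methylpent-3-en-1-yl butanoate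
Product: 21 (R)-1-(5,8-dimethoxy-1,4-dihydro-1,4-epoxynaphthalen-2-yl)-4-methylpent-3-en-1-yl butanoate (both bridgehead epimers), via 3,6-dimethoxybenzyne 20 (not isolated)
Conditions: CsF (3 equiv), 8 (1.5 equiv), MeCN, rt
Reagents that add atoms: none
Why: Fluoride attacks silicon of 8 and the developing aryl anion expels the ortho triflate, giving 3,6-dimethoxybenzyne 20 at room temperature; its strained, electrophilic triple bond is captured by the furan of 19 in a concerted suprafacial [π4s+π2s] cycloaddition across furan C2 and C5, which forms the C1–C8a and C4–C4a bonds. The closest known reaction type is Kobayashi aryne generation with in situ furan Diels–Alder trapping, which is established for ortho-silylaryl triflates and for 3,6-dimethoxybenzyne with furan itself. The one new ring, the six-membered carbocycle C1–C2–C3–C4–C4a–C8a, closes by intermolecular [4+2] cycloaddition with both σ-bonds made in the same event, and the furan oxygen is carried along as the 1,4-epoxy bridge. The two bridgehead stereocentres C1 and C4 are necessarily cis across the bridge but are not controlled relative to C1', which is acceptable because both are erased in step 9; C1' itself takes no part. The step needs chemoselectivity for the furan diene over an ene or [2+2] reaction at the C3'=C4' alkene and over fluoride attack on the ester, which the much higher aryne reactivity of furan and the low basicity of CsF in MeCN should secure. No regiocontrol is needed, because the aryne has a mirror plane bisecting the triple bond and both orientations give the same constitution.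

**Step 9**
Reactants: 21 (R)-1-(5,8-dimethoxy-1,4-dihydro-1,4-epoxynaphthalen-2-yl)-4-methylpent-3-en-1-yl butanoate
Product: 24 (R)-1-(5,8-dimethoxy-1,4-dioxo-1,4-dihydronaphthalen-2-yl)-4-methylpent-3-en-1-yl butanoate, via 3-substituted 1-naphthol 22 (not isolated), via 2-substituted 1-naphthol 23 (not isolated)
Conditions: (i) Cu(OTf)2 (5 mol %), DCE, 0 °C→rt, Ar; filter through NaHCO3/Celite, concentrate; (ii) salcomine (10 mol %), O2 (1 atm), MeCN, rt
Reagents that add atoms: dioxygen, O=O
Why: Coordination of the Lewis acid to the bridging oxygen triggers C–O ionisation to a methoxy-stabilised benzylic allyl cation, 1,2-hydride shift and tautomerisation (the classical 1,4-epoxy-1,4-dihydronaphthalene to 1-naphthol isomerisation), and each of the two naphthols that can result has a free para position that the cobalt–dioxygen complex oxygenates (salcomine oxidation of phenols to p-quinones), so both converge on the same 2-substituted quinone.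

**Step 10**
Reactants: 24 (R)-1-(5,8-dimethoxy-1,4-dioxo-1,4-dihydronaphthalen-2-yl)-4-methylpent-3-en-1-yl butanoate
Product: 26 butylshikonin, (R)-1-(5,8-dihydroxy-1,4-dioxo-1,4-dihydronaphthalen-2-yl)-4-methylpent-3-en-1-yl butanoate, via naphthodiquinone 25 (not isolated)
Conditions: AgO, 6 M HNO3, 1,4-dioxane, rt, minutes; then aq. Na2S2O4/CHCl3 work-up
Reagents that add atoms: water, O (supplies the two new carbonyl oxygens by ipso substitution)
Why: Argentic oxide oxidative demethylation (Rapoport conditions) converts the p-dimethoxy ring into a second quinone by ipso attack of water and loss of methanol in a reaction short enough to spare ester and alkene, and two-electron reduction of the diquinone by dithionite on work-up should give the hydrogen-bonded naphthazarin with C1' unchanged.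

**Compound list**

1 | 2,5-dimethoxyphenol | COc1ccc(OC)c(O)c1 | starting material
2 | 2,5-dimethoxyphenyl N-isopropylcarbamate | COc1ccc(OC)c(OC(=O)NC(C)C)c1 | intermediate
3 | 2,5-dimethoxyphenyl N-isopropyl-N-(trimethylsilyl)carbamate (formed in situ) | COc1ccc(OC)c(OC(=O)N(C(C)C)[Si](C)(C)C)c1 | intermediate
4 | 2-lithio-3,6-dimethoxyphenyl N-isopropyl-N-(trimethylsilyl)carbamate (formed in situ) | COc1ccc(OC)c(OC(=O)N(C(C)C)[Si](C)(C)C)c1[Li] | intermediate
5 | 3,6-dimethoxy-2-(trimethylsilyl)phenyl N-isopropyl-N-(trimethylsilyl)carbamate (formed in situ) | COc1ccc(OC)c(OC(=O)N(C(C)C)[Si](C)(C)C)c1[Si](C)(C)C | intermediate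
6 | 3,6-dimethoxy-2-(trimethylsilyl)phenyl N-isopropylcarbamate | COc1ccc(OC)c(OC(=O)NC(C)C)c1[Si](C)(C)C | intermediate
7 | 3,6-dimethoxy-2-(trimethylsilyl)phenol (formed in situ) | COc1ccc(OC)c(O)c1[Si](C)(C)C | intermediate
8 | 3,6-dimethoxy-2-(trimethylsilyl)phenyl trifluoromethanesulfonate | COc1ccc(OC)c(OS(=O)(=O)C(F)(F)F)c1[Si](C)(C)C | intermediate
9 | 4-methylpent-3-enoic acid | CC(C)=CCC(=O)O | starting material
10 | 1-(1H-imidazol-1-yl)-4-methylpent-3-en-1-one (formed in situ) | CC(C)=CCC(=O)n1ccnc1 | intermediate
11 | N-methoxy-N,4-dimethylpent-3-enamide | CC(C)=CCC(=O)N(C)OC | intermediate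
12 | 3-bromofuran | Brc1ccoc1 | starting material
13 | furan-3-yllithium (formed in situ) | [Li]c1ccoc1 | intermediate
14 | lithium 1-(furan-3-yl)-1-[methoxy(methyl)amino]-4-methylpent-3-en-1-olate (formed in situ) | [Li]OC(CC=C(C)C)(c1ccoc1)N(C)OC | intermediate
15 | 1-(furan-3-yl)-4-methylpent-3-en-1-one | CC(C)=CCC(=O)c1ccoc1 | intermediate
16 | (R)-2-{[1-(furan-3-yl)-4-methylpent-3-en-1-yl]oxy}-1,3,2-benzodioxaborole (formed in situ) | CC(C)=CC[C@@H](OB1Oc2ccccc2O1)c1ccoc1 | intermediate
17 | (R)-1-(furan-3-yl)-4-methylpent-3-en-1-ol | CC(C)=CC[C@@H](O)c1ccoc1 | intermediate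
18 | butanoic anhydride | CCCC(=O)OC(=O)CCC | starting material
19 | (R)-1-(furan-3-yl)-4-methylpent-3-en-1-yl butanoate | CCCC(=O)O[C@H](CC=C(C)C)c1ccoc1 | intermediate
20 | 3,6-dimethoxybenzyne (formed in situ) | COC1=CC=C(OC)C#C1 | intermediate
21 | (R)-1-(5,8-dimethoxy-1,4-dihydro-1,4-epoxynaphthalen-2-yl)-4-methylpent-3-en-1-yl butanoate, both bridgehead epimers | CCCC(=O)O[C@H](CC=C(C)C)C1=CC2OC1c1c(OC)ccc(OC)c12 | intermediate
22 | (R)-1-(4-hydroxy-5,8-dimethoxynaphthalen-2-yl)-4-methylpent-3-en-1-yl butanoate (formed in situ) | CCCC(=O)O[C@H](CC=C(C)C)c1cc(O)c2c(OC)ccc(OC)c2c1 | intermediate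
23 | (R)-1-(1-hydroxy-5,8-dimethoxynaphthalen-2-yl)-4-methylpent-3-en-1-yl butanoate (formed in situ) | CCCC(=O)O[C@H](CC=C(C)C)c1ccc2c(OC)ccc(OC)c2c1O | intermediate
24 | (R)-1-(5,8-dimethoxy-1,4-dioxo-1,4-dihydronaphthalen-2-yl)-4-methylpent-3-en-1-yl butanoate | CCCC(=O)O[C@H](CC=C(C)C)C1=CC(=O)c2c(OC)ccc(OC)c2C1=O | intermediate
25 | (R)-4-methyl-1-(1,4,5,8-tetraoxo-1,4,5,8-tetrahydronaphthalen-2-yl)pent-3-en-1-yl butanoate (formed in situ) | CCCC(=O)O[C@H](CC=C(C)C)C1=CC(=O)C2=C(C1=O)C(=O)C=CC2=O | intermediate
26 | butylshikonin, (R)-1-(5,8-dihydroxy-1,4-dioxo-1,4-dihydronaphthalen-2-yl)-4-methylpent-3-en-1-yl butanoate | CCCC(=O)O[C@H](CC=C(C)C)C1=CC(=O)c2c(O)ccc(O)c2C1=O | target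

**Totals**

Total step count: 10. Longest linear sequence: 7 steps (steps 4–10, from 4-methylpent-3-enoic acid); the aryne arm (steps 1–3) joins at step 8.

**Steps most likely to fail**

1. Step 9. Once the ring has opened, the naphthol with the side chain ortho to the hydroxyl can lose butanoate under the Lewis acid (quinone-methide-type ionisation, which would also erode the C1' configuration), and cationic species can attack the trisubstituted alkene. The fallback sets out from 17 and comes back at 24, carrying C1'–O as a silyl ether, a much poorer leaving group that cannot form an acyloxonium ion. Alcohol 17 is silylated (TBSCl, imidazole, DMF) to (R)-tert-butyl{[1-(furan-3-yl)-4-methylpent-3-en-1-yl]oxy}dimethylsilane F1. This is taken through the aryne cycloaddition with 8 (CsF, MeCN) to (R)-tert-butyl{[1-(5,8-dimethoxy-1,4-dihydro-1,4-epoxynaphthalen-2-yl)-4-methylpent-3-en-1-yl]oxy}dimethylsilane F2. The same Lewis-acid opening should give (R)-3-{1-[(tert-butyldimethylsilyl)oxy]-4-methylpent-3-en-1-yl}-5,8-dimethoxynaphthalen-1-ol F3 and (R)-2-{1-[(tert-butyldimethylsilyl)oxy]-4-methylpent-3-en-1-yl}-5,8-dimethoxynaphthalen-1-ol F4, and salcomine/O2 should give (R)-2-{1-[(tert-butyldimethylsilyl)oxy]-4-methylpent-3-en-1-yl}-5,8-dimethoxynaphthalene-1,4-dione F5. HF·pyridine in THF then frees (R)-2-(1-hydroxy-4-methylpent-3-en-1-yl)-5,8-dimethoxynaphthalene-1,4-dione F6, which is butanoylated with 18 (Et3N, DMAP) to 24.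

2. Step 10. The dimethoxy ring is deactivated by the two quinone carbonyls, so oxidation may be slow, and longer exposure to Ag(II)/nitric acid invites attack on the alkene and ester hydrolysis. The fallback sets out from 24 and comes back at 26, oxidising from the other ring instead. Reductive acetylation (Zn, Ac2O, NaOAc) gives (R)-1-(1,4-diacetoxy-5,8-dimethoxynaphthalen-2-yl)-4-methylpent-3-en-1-yl butanoate F7, in which the dimethoxy ring is now the electron-rich one. Ceric ammonium nitrate (MeCN/H2O, 0 °C), a reagent known to tolerate this side chain, should convert it into (R)-1-(1,4-diacetoxy-5,8-dioxo-5,8-dihydronaphthalen-2-yl)-4-methylpent-3-en-1-yl butanoate F8. Brief methanolysis (cat. K2CO3, MeOH, 0 °C, then acidification) removes the activated aryl acetates while the secondary alkyl butanoate stays; the 1,4-dihydroxy-5,8-dione so formed is the tautomer of 26.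

3. Step 6. Facial discrimination between the small planar 3-furyl group and the CH2 chain may be insufficient, and the β,γ-alkene may migrate into conjugation at the ketone stage. The fallback sets out from 12 and comes back at 17, avoiding the ketone (and the enolisable Weinreb amide of step 5) altogether. 3-Bromofuran 12 is lithiated as in step 5 and formylated with DMF to furan-3-carbaldehyde F9. Brown allylation with (+)-Ipc2B(allyl) (from (−)-α-pinene; Et2O, −78 °C, ethanolamine work-up), the antipode that gives (R)-1-aryl-3-buten-1-ols, should give (R)-1-(furan-3-yl)but-3-en-1-ol F10. Cross-metathesis with 2-methyl-2-butene (Grubbs second-generation catalyst) then installs the trisubstituted alkene and gives 17.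

**Further compounds**

F1 | step 9 | (R)-tert-butyl{[1-(furan-3-yl)-4-methylpent-3-en-1-yl]oxy}dimethylsilane | CC(C)(C)[Si](C)(C)O[C@H](CC=C(C)C)c1ccoc1
F2 | step 9 | (R)-tert-butyl{[1-(5,8-dimethoxy-1,4-dihydro-1,4-epoxynaphthalen-2-yl)-4-methylpent-3-en-1-yl]oxy}dimethylsilane, both bridgehead epimers | CC(C)(C)[Si](C)(C)O[C@H](CC=C(C)C)C1=CC2OC1c1c(OC)ccc(OC)c12
F3 | step 9 | (R)-3-{1-[(tert-butyldimethylsilyl)oxy]-4-methylpent-3-en-1-yl}-5,8-dimethoxynaphthalen-1-ol | CC(C)(C)[Si](C)(C)O[C@H](CC=C(C)C)c1cc(O)c2c(OC)ccc(OC)c2c1
F4 | step 9 | (R)-2-{1-[(tert-butyldimethylsilyl)oxy]-4-methylpent-3-en-1-yl}-5,8-dimethoxynaphthalen-1-ol | CC(C)(C)[Si](C)(C)O[C@H](CC=C(C)C)c1ccc2c(OC)ccc(OC)c2c1O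
F5 | step 9 | (R)-2-{1-[(tert-butyldimethylsilyl)oxy]-4-methylpent-3-en-1-yl}-5,8-dimethoxynaphthalene-1,4-dione | CC(C)(C)[Si](C)(C)O[C@H](CC=C(C)C)C1=CC(=O)c2c(OC)ccc(OC)c2C1=O
F6 | step 9 | (R)-2-(1-hydroxy-4-methylpent-3-en-1-yl)-5,8-dimethoxynaphthalene-1,4-dione | CC(C)=CC[C@@H](O)C1=CC(=O)c2c(OC)ccc(OC)c2C1=O
F7 | step 10 | (R)-1-(1,4-diacetoxy-5,8-dimethoxynaphthalen-2-yl)-4-methylpent-3-en-1-yl butanoate | CCCC(=O)O[C@H](CC=C(C)C)c1cc(OC(C)=O)c2c(OC)ccc(OC)c2c1OC(C)=O
F8 | step 10 | (R)-1-(1,4-diacetoxy-5,8-dioxo-5,8-dihydronaphthalen-2-yl)-4-methylpent-3-en-1-yl butanoate | CCCC(=O)O[C@H](CC=C(C)C)c1cc(OC(C)=O)c2C(=O)C=CC(=O)c2c1OC(C)=O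
F9 | step 6 | furan-3-carbaldehyde | O=Cc1ccoc1
F10 | step 6 | (R)-1-(furan-3-yl)but-3-en-1-ol | C=CC[C@@H](O)c1ccoc1
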